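**Plan**

- Retrosynthesis: the butenolide is opened at its ring C=C bond and its lactone C–O bond (intramolecular Horner–Wadsworth–Emmons olefination of a ketol phosphonoacetate), leading back to an α-hydroxy methyl ester. The side chain (C-1 carbinol to C-10 on the cyclohexene ring) is then cut at C-2–C-3 and C-4–C-5, and the remaining chain at C-6–C-7 and C-8–CH3.
- Enabling feature: the C-3=C-4 alkene carries CH2OH on C-4 on the same side as C-2 and the C-5 chain on the opposite side. This 2-alkylated (Z)-allylic alcohol is what anti addition of a carbon–magnesium bond across propargyl alcohol, followed by retentive alkylation of the vinylmagnesium, leaves behind.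
- Forward order: dihydro-β-ionone → terminal alkyne → (E)-homoallylic alcohol → bromide → Grignard reagent; three-component union with propargyl alcohol and methyl (R)-glycidate; silylation, chloromethyl ketone, butenolide closure (the only ring made; the cyclohexene ring is bought), desilylation.
- Stereochemistry: C-1 (R) comes from methyl (R)-glycidate, whose stereogenic carbon is never attacked; 7E comes from syn methylalumination; 3Z from anti carbomagnesiation with retentive trapping.

Key step: step 5

Remark: side-chain numbering C-1 (carbinol) to C-10 (ring-bound CH2) is used in the discussion; Grignard reagent 9 is counted as a route compound although it is handled only as a titrated ethereal solution.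

**Route**

Step 1
Reactants: 1 dihydro-β-ionone [4-(2,6,6-trimethylcyclohex-1-en-1-yl)butan-2-one]
Product: 3 2-(but-3-yn-1-yl)-1,3,3-trimethylcyclohex-1-ene, via enol phosphate 2 (not isolated)
Conditions: LiN(iPr)2 (1.05 equiv), THF, −78 °C; ClP(O)(OEt)2, −78 °C → rt; then LiN(iPr)2 (2.3 equiv), THF, −78 °C → rt; H2O
Reagents that add atoms: none
Why: Kinetic deprotonation at the methyl group, O-phosphorylation and amide-induced β-elimination of the enol phosphate make up the standard methyl ketone to terminal alkyne conversion (enol phosphate elimination), and the tetrasubstituted ring olefin is inert to the base.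

Step 2
Reactants: 3 2-(but-3-yn-1-yl)-1,3,3-trimethylcyclohex-1-ene; 4 ethylene oxide
Product: 7 (E)-4-methyl-6-(2,6,6-trimethylcyclohex-1-en-1-yl)hex-3-en-1-ol, via alkenylalane 5 (not isolated), via lithium alanate 6 (not isolated)
Conditions: Me3Al (2 equiv), Cp2ZrCl2 (0.25 equiv), CH2Cl2, rt; volatiles removed, hexane; n-BuLi, THF, 0 °C; 4, 0 °C → rt; cold 1 M HCl
Reagents that add atoms: trimethylaluminium, C[Al](C)C
Why: Zirconium-catalysed methylalumination of the terminal alkyne (Negishi carboalumination) adds methyl and aluminium syn with methyl on the internal carbon, which fixes the E geometry, and the butyl ate complex transfers its alkenyl group to ethylene oxide with retention to give the homoallylic alcohol.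

Step 3
Reactants: 7 (E)-4-methyl-6-(2,6,6-trimethylcyclohex-1-en-1-yl)hex-3-en-1-ol
Product: 8 2-[(E)-6-bromo-3-methylhex-3-en-1-yl]-1,3,3-trimethylcyclohex-1-ene
Conditions: CBr4, PPh3, CH2Cl2, 0 °C
Reagents that add atoms: carbon tetrabromide, BrC(Br)(Br)Br
Why: The Appel reaction converts the primary alcohol to the bromide by SN2 displacement of the oxyphosphonium under neutral conditions that leave both olefins untouched.

Step 4
Reactants: 8 2-[(E)-6-bromo-3-methylhex-3-en-1-yl]-1,3,3-trimethylcyclohex-1-ene
Product: 9 (E)-[4-methyl-6-(2,6,6-trimethylcyclohex-1-en-1-yl)hex-3-en-1-yl]magnesium bromide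
Conditions: Mg turnings (I2-activated), Et2O, gentle reflux → rt; titrated and used as solution
Reagents that add atoms: magnesium, [Mg]
Why: Grignard formation by insertion of magnesium metal into the primary C–Br bond is routine, and the homoallyl to cyclopropylcarbinyl rearrangement that could scramble the olefin would have to pass through a tertiary cyclopropylcarbinyl magnesium species and should not compete.

Step 5
Reactants: 9 (E)-[4-methyl-6-(2,6,6-trimethylcyclohex-1-en-1-yl)hex-3-en-1-yl]magnesium bromide; 10 propargyl alcohol (prop-2-yn-1-ol); 11 methyl (R)-glycidate [methyl (2R)-oxirane-2-carboxylate]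
Product: 14 methyl (2R,4Z,8E)-2-hydroxy-5-(hydroxymethyl)-9-methyl-11-(2,6,6-trimethylcyclohex-1-en-1-yl)undeca-4,8-dienoate, via bromomagnesium prop-2-yn-1-olate 12 (not isolated), via vinylmagnesium chelate 13 (not isolated)
Conditions: 10, EtMgBr (1.0 equiv), Et2O, 0 °C; CuI (10 mol %), 9 (1.2 equiv), 0 °C → rt; THF, 11 (1.5 equiv), −40 → −20 °C; sat. aq NH4Cl
Reagents that add atoms: none
Why: Proposed new method: an alkylcopper formed from 9 and catalytic CuI adds across the alkyne of alkoxide 12 with the alkyl group going to the carbon next to CH2O and the metal to the terminal carbon anti to it, magnesium being held by the alkoxide in the five-membered O–Mg–C chelate 13 (C-4–C-5 formed), and 13, again through copper, attacks the CH2 carbon of epoxide 11 in an SN2 opening with retention at the vinyl carbon (C-2–C-3 formed). The closest known reaction types are the CuI-catalysed anti-carbomagnesiation of propargylic alcohols with trapping of the chelated vinylmagnesium by iodine, carbonyl compounds or allylic halides, and the CuI-catalysed opening of glycidic esters at their CH2 carbon by vinyl Grignard reagents; using the chelated vinylmagnesium as the epoxide-opening nucleophile in the same flask is the untested part. No ring of the product is closed, the chelate ring of 13 being broken on work-up, and no stereocentre is created: the R centre is carried in from 11, whose oxygen-bearing carbon is not touched, and the C-3=C-4 geometry (CH2OH cis to C-2) follows from anti addition plus retentive substitution. The step needs carbon delivery next to CH2O, anti addition, and attack at the epoxide CH2 in preference to the ester; alkoxide chelation secures the first two, and the unhindered epoxide terminus together with copper catalysis at low temperature secures the third. A small excess of 9 is used so that the acetylenic C–H of unreacted 12 cannot protonate 13, and correspondingly more 11 is charged to absorb that excess.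

Step 6
Reactants: 14 methyl (2R,4Z,8E)-2-hydroxy-5-(hydroxymethyl)-9-methyl-11-(2,6,6-trimethylcyclohex-1-en-1-yl)undeca-4,8-dienoate
Product: 15 methyl (2R,4Z,8E)-2-[(tert-butyldimethylsilyl)oxy]-5-{[(tert-butyldimethylsilyl)oxy]methyl}-9-methyl-11-(2,6,6-trimethylcyclohex-1-en-1-yl)undeca-4,8-dienoate
Conditions: TBSCl, imidazole, DMF, rt
Reagents that add atoms: tert-butyldimethylsilyl chloride, CC(C)(C)[Si](C)(C)Cl
Why: Imidazole-promoted silylation in DMF protects both the primary allylic and the secondary α-hydroxy ester hydroxyl without enolising the ester, so the R centre is kept.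

Step 7
Reactants: 15 methyl (2R,4Z,8E)-2-[(tert-butyldimethylsilyl)oxy]-5-{[(tert-butyldimethylsilyl)oxy]methyl}-9-methyl-11-(2,6,6-trimethylcyclohex-1-en-1-yl)undeca-4,8-dienoate
Product: 16 (3R,5Z,9E)-3-[(tert-butyldimethylsilyl)oxy]-6-{[(tert-butyldimethylsilyl)oxy]methyl}-1-chloro-10-methyl-12-(2,6,6-trimethylcyclohex-1-en-1-yl)dodeca-5,9-dien-2-one
Conditions: ICH2Cl, MeLi·LiBr, THF, −78 °C; sat. aq NH4Cl, −78 °C → rt
Reagents that add atoms: chloroiodomethane, ClCI
Why: Chloromethyllithium generated in situ by iodine–lithium exchange adds once to the α-silyloxy ester (carbenoid homologation of esters to chloromethyl ketones, known for α-alkoxy and α-amino esters), because the lithium hemiketal is stable at −78 °C and collapses to the ketone only on quench, which also avoids enolisation next to the stereocentre.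

Step 8
Reactants: 16 (3R,5Z,9E)-3-[(tert-butyldimethylsilyl)oxy]-6-{[(tert-butyldimethylsilyl)oxy]methyl}-1-chloro-10-methyl-12-(2,6,6-trimethylcyclohex-1-en-1-yl)dodeca-5,9-dien-2-one
Product: 18 4-[(1R,3Z,7E)-1-[(tert-butyldimethylsilyl)oxy]-4-{[(tert-butyldimethylsilyl)oxy]methyl}-8-methyl-10-(2,6,6-trimethylcyclohex-1-en-1-yl)deca-3,7-dien-1-yl]furan-2(5H)-one, via phosphonoacetate ester 17 (not isolated)
Conditions: (EtO)2P(O)CH2CO2H (1.5 equiv), Cs2CO3 (0.7 equiv), NaI (cat.), MeCN, rt; then LiCl, iPr2NEt, rt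
Reagents that add atoms: diethylphosphonoacetic acid, CCOP(=O)(CC(=O)O)OCC
Why: SN2 displacement of the activated chloride by the caesium carboxylate gives the ketol phosphonoacetate, which closes the five-membered lactone by intramolecular Horner–Wadsworth–Emmons olefination under Masamune–Roush conditions, a base system mild enough that it should not enolise the α-silyloxy ketone.

Step 9
Reactants: 18 4-[(1R,3Z,7E)-1-[(tert-butyldimethylsilyl)oxy]-4-{[(tert-butyldimethylsilyl)oxy]methyl}-8-methyl-10-(2,6,6-trimethylcyclohex-1-en-1-yl)deca-3,7-dien-1-yl]furan-2(5H)-one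
Product: 19 4-[(1R,3Z,7E)-1-hydroxy-4-(hydroxymethyl)-8-methyl-10-(2,6,6-trimethylcyclohex-1-en-1-yl)deca-3,7-dien-1-yl]furan-2(5H)-one
Conditions: HF·pyridine, pyridine, THF, 0 °C → rt
Reagents that add atoms: none
Why: Fluoride-driven cleavage of both silyl ethers (desilylation) under pyridine-buffered conditions avoids the basic medium that could deprotonate the butenolide and the strong acid that could cyclise the polyene.

**Compound list**

1 | dihydro-β-ionone [4-(2,6,6-trimethylcyclohex-1-en-1-yl)butan-2-one] | CC(=O)CCC1=C(C)CCCC1(C)C | starting material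
2 | diethyl 4-(2,6,6-trimethylcyclohex-1-en-1-yl)but-1-en-2-yl phosphate (enol phosphate) | C=C(CCC1=C(C)CCCC1(C)C)OP(=O)(OCC)OCC | intermediate
3 | 2-(but-3-yn-1-yl)-1,3,3-trimethylcyclohex-1-ene | C#CCCC1=C(C)CCCC1(C)C | intermediate
4 | ethylene oxide (oxirane) | C1CO1 | starting material
5 | dimethyl[(E)-2-methyl-4-(2,6,6-trimethylcyclohex-1-en-1-yl)but-1-en-1-yl]alane (alkenylalane) | CC1=C(CC/C(C)=C/[Al](C)C)C(C)(C)CCC1 | intermediate
6 | lithium butyl(dimethyl)[(E)-2-methyl-4-(2,6,6-trimethylcyclohex-1-en-1-yl)but-1-en-1-yl]alanate (lithium alanate) | CC1=C(CC/C(C)=C/[Al-](C)(C)CCCC)C(C)(C)CCC1.[Li+] | intermediate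
7 | (E)-4-methyl-6-(2,6,6-trimethylcyclohex-1-en-1-yl)hex-3-en-1-ol | CC1=C(CC/C(C)=C/CCO)C(C)(C)CCC1 | intermediate
8 | 2-[(E)-6-bromo-3-methylhex-3-en-1-yl]-1,3,3-trimethylcyclohex-1-ene | CC1=C(CC/C(C)=C/CCBr)C(C)(C)CCC1 | intermediate
9 | (E)-[4-methyl-6-(2,6,6-trimethylcyclohex-1-en-1-yl)hex-3-en-1-yl]magnesium bromide | CC1=C(CC/C(C)=C/CC[Mg]Br)C(C)(C)CCC1 | intermediate
10 | propargyl alcohol (prop-2-yn-1-ol) | C#CCO | starting material
11 | methyl (R)-glycidate [methyl (2R)-oxirane-2-carboxylate] | COC(=O)[C@H]1CO1 | starting material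
12 | bromomagnesium prop-2-yn-1-olate | C#CCO[Mg]Br | intermediate
13 | 4-[(E)-4-methyl-6-(2,6,6-trimethylcyclohex-1-en-1-yl)hex-3-en-1-yl]-2,5-dihydro-1,2-oxamagnesole (vinylmagnesium chelate, Mg on the former alkyne terminus cis to CH2O) | CC1=C(CC/C(C)=C/CCC2=C[Mg]OC2)C(C)(C)CCC1 | intermediate
14 | methyl (2R,4Z,8E)-2-hydroxy-5-(hydroxymethyl)-9-methyl-11-(2,6,6-trimethylcyclohex-1-en-1-yl)undeca-4,8-dienoate | CC1=C(CC/C(C)=C/CC/C(=C/C[C@@H](O)C(=O)OC)CO)C(C)(C)CCC1 | intermediate
15 | methyl (2R,4Z,8E)-2-[(tert-butyldimethylsilyl)oxy]-5-{[(tert-butyldimethylsilyl)oxy]methyl}-9-methyl-11-(2,6,6-trimethylcyclohex-1-en-1-yl)undeca-4,8-dienoate | CC1=C(CC/C(C)=C/CC/C(=C/C[C@@H](O[Si](C)(C)C(C)(C)C)C(=O)OC)CO[Si](C)(C)C(C)(C)C)C(C)(C)CCC1 | intermediate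
16 | (3R,5Z,9E)-3-[(tert-butyldimethylsilyl)oxy]-6-{[(tert-butyldimethylsilyl)oxy]methyl}-1-chloro-10-methyl-12-(2,6,6-trimethylcyclohex-1-en-1-yl)dodeca-5,9-dien-2-one | CC1=C(CC/C(C)=C/CC/C(=C/C[C@@H](O[Si](C)(C)C(C)(C)C)C(=O)CCl)CO[Si](C)(C)C(C)(C)C)C(C)(C)CCC1 | intermediate
17 | (3R,5Z,9E)-3-[(tert-butyldimethylsilyl)oxy]-6-{[(tert-butyldimethylsilyl)oxy]methyl}-10-methyl-2-oxo-12-(2,6,6-trimethylcyclohex-1-en-1-yl)dodeca-5,9-dien-1-yl 2-(diethoxyphosphoryl)acetate (phosphonoacetate ester) | CC1=C(CC/C(C)=C/CC/C(=C/C[C@@H](O[Si](C)(C)C(C)(C)C)C(=O)COC(=O)CP(=O)(OCC)OCC)CO[Si](C)(C)C(C)(C)C)C(C)(C)CCC1 | intermediate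
18 | 4-[(1R,3Z,7E)-1-[(tert-butyldimethylsilyl)oxy]-4-{[(tert-butyldimethylsilyl)oxy]methyl}-8-methyl-10-(2,6,6-trimethylcyclohex-1-en-1-yl)deca-3,7-dien-1-yl]furan-2(5H)-one | CC1=C(CC/C(C)=C/CC/C(=C/C[C@@H](O[Si](C)(C)C(C)(C)C)C2=CC(=O)OC2)CO[Si](C)(C)C(C)(C)C)C(C)(C)CCC1 | intermediate
19 | 4-[(1R,3Z,7E)-1-hydroxy-4-(hydroxymethyl)-8-methyl-10-(2,6,6-trimethylcyclohex-1-en-1-yl)deca-3,7-dien-1-yl]furan-2(5H)-one (CNP0151336.2) | CC1=C(CC/C(C)=C/CC/C(=C/C[C@@H](O)C2=CC(=O)OC2)CO)C(C)(C)CCC1 | target

**Step count and risks**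

Total steps: 9. Longest linear sequence: 9 steps, from dihydro-β-ionone 1; compounds 4, 10 and 11 are bought.

Steps most likely to fail:

1. Step 5 (three-component coupling). The vinylmagnesium may be protonated by acetylenic C–H before it is trapped. Transfer of the chelated vinyl group to the epoxide may also be so slow that ester addition or opening of the epoxide by bromide takes over.
   Fallback, setting out from 9 and 10 and returning at 15: the carbomagnesiation is run in its established form with excess 9 and the chelate 13 is quenched with iodine to give (Z)-3-iodo-2-[(E)-4-methyl-6-(2,6,6-trimethylcyclohex-1-en-1-yl)hex-3-en-1-yl]prop-2-en-1-ol F1. Silylation (TBSCl, imidazole, DMF) gives its tert-butyldimethylsilyl ether F2. Iodine–magnesium exchange with iPrMgCl·LiCl in THF gives the alkenylmagnesium chloride F3, which under CuI catalysis at −78 → −40 °C opens 11 at its CH2 carbon, as ordinary vinyl Grignard reagents are known to do, to give the mono-silylated hydroxy ester F4. Silylation of the remaining secondary hydroxyl then delivers 15. The same two bonds are formed, in two flasks instead of one.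

2. Step 7 (chloromethyl ketone). The tetrahedral intermediate may collapse before the quench, so that a second carbenoid adds, or methyllithium may attack the ester directly.
   Fallback, setting out from 15 and returning at 16: aminolysis with Me(MeO)NH·HCl and iPrMgCl in THF at −20 °C gives the Weinreb amide F5, whose chelated adduct with chloromethyllithium (ICH2Cl, MeLi·LiBr, THF, −78 °C) cannot over-add and releases 16 on work-up.

3. Step 8 (butenolide closure). The silyloxy-bearing carbon may epimerise by enolisation of the ketone during displacement or olefination, or the olefination onto the hindered ketone may be slow under the mild base.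
   Fallback, setting out from 16 and returning at 18: displacement with HCO2Na (NaI cat., DMF, rt) gives the formate ester F6, mild methanolysis (NaHCO3, MeOH, 0 °C) frees the hydroxymethyl ketone F7, and heating F7 with the Bestmann ylide Ph3P=C=C=O in toluene gives 18 by O-acylation and intramolecular Wittig olefination under neutral conditions.

**Further compounds**

F1 | step 5 | (Z)-3-iodo-2-[(E)-4-methyl-6-(2,6,6-trimethylcyclohex-1-en-1-yl)hex-3-en-1-yl]prop-2-en-1-ol | CC1=C(CC/C(C)=C/CC/C(=C/I)CO)C(C)(C)CCC1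
F2 | step 5 | tert-butyl({(Z)-3-iodo-2-[(E)-4-methyl-6-(2,6,6-trimethylcyclohex-1-en-1-yl)hex-3-en-1-yl]prop-2-en-1-yl}oxy)dimethylsilane | CC1=C(CC/C(C)=C/CC/C(=C/I)CO[Si](C)(C)C(C)(C)C)C(C)(C)CCC1
F3 | step 5 | {(Z)-3-[(tert-butyldimethylsilyl)oxy]-2-[(E)-4-methyl-6-(2,6,6-trimethylcyclohex-1-en-1-yl)hex-3-en-1-yl]prop-1-en-1-yl}magnesium chloride | CC1=C(CC/C(C)=C/CC/C(=C/[Mg]Cl)CO[Si](C)(C)C(C)(C)C)C(C)(C)CCC1
F4 | step 5 | methyl (2R,4Z,8E)-5-{[(tert-butyldimethylsilyl)oxy]methyl}-2-hydroxy-9-methyl-11-(2,6,6-trimethylcyclohex-1-en-1-yl)undeca-4,8-dienoate | CC1=C(CC/C(C)=C/CC/C(=C/C[C@@H](O)C(=O)OC)CO[Si](C)(C)C(C)(C)C)C(C)(C)CCC1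
F5 | step 7 | (2R,4Z,8E)-2-[(tert-butyldimethylsilyl)oxy]-5-{[(tert-butyldimethylsilyl)oxy]methyl}-N-methoxy-N,9-dimethyl-11-(2,6,6-trimethylcyclohex-1-en-1-yl)undeca-4,8-dienamide | CC1=C(CC/C(C)=C/CC/C(=C/C[C@@H](O[Si](C)(C)C(C)(C)C)C(=O)N(C)OC)CO[Si](C)(C)C(C)(C)C)C(C)(C)CCC1
F6 | step 8 | (3R,5Z,9E)-3-[(tert-butyldimethylsilyl)oxy]-6-{[(tert-butyldimethylsilyl)oxy]methyl}-10-methyl-2-oxo-12-(2,6,6-trimethylcyclohex-1-en-1-yl)dodeca-5,9-dien-1-yl formate | CC1=C(CC/C(C)=C/CC/C(=C/C[C@@H](O[Si](C)(C)C(C)(C)C)C(=O)COC=O)CO[Si](C)(C)C(C)(C)C)C(C)(C)CCC1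
F7 | step 8 | (3R,5Z,9E)-3-[(tert-butyldimethylsilyl)oxy]-6-{[(tert-butyldimethylsilyl)oxy]methyl}-1-hydroxy-10-methyl-12-(2,6,6-trimethylcyclohex-1-en-1-yl)dodeca-5,9-dien-2-one | CC1=C(CC/C(C)=C/CC/C(=C/C[C@@H](O[Si](C)(C)C(C)(C)C)C(=O)CO)CO[Si](C)(C)C(C)(C)C)C(C)(C)CCC1
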